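**Strategy.** Ring A is disconnected at C1–C2 (labdane numbering), the one ring bond that joins two unsubstituted methylenes, between quaternary C10 and C3. The key step forges it by ring-closing metathesis of a C10 propenyl arm with a C4 allyl arm on an enantioenriched ring B, then saturates it in the same flask, giving a Δ5-octalin. The precursor is a cyclohexene carrying both arms, made by a catalytic asymmetric conjugate addition–allylation (C9, C10) and an aldol–dehydration (C4–C5). The rigid bicycle then sets C4 (dienolate methylation) and C5/C6 (hydroboration) from its α-face; the Z-diene and the exocyclic methylene are installed last.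

Key step: step 7

Remark: labdane numbering (C1–C20) is used for ring B and bicyclic compounds, α/β mean opposite to/on the face of the C10 methyl group, and 1, 4, 8 and all reagents are taken as commercial.

**Step 1**
Reactants: 1 1,4-dioxaspiro[4.5]dec-6-en-8-one
Product: 2 7-iodo-1,4-dioxaspiro[4.5]dec-6-en-8-one
Conditions: I2, pyridine, CH2Cl2, 0 °C → rt
Reagents that add atoms: iodine, II
Why: Pyridine-mediated α-iodination of the enone (conjugate addition of pyridine, iodination of the enolate, elimination) should functionalise the future C10 without touching the ketal; no stereocentre is formed.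

**Step 2**
Reactants: 2 7-iodo-1,4-dioxaspiro[4.5]dec-6-en-8-one
Product: 3 7-methyl-1,4-dioxaspiro[4.5]dec-6-en-8-one
Conditions: MeZnCl, Pd(PPh3)4 (5 mol %), THF, rt
Reagents that add atoms: methylzinc chloride, C[Zn]Cl
Why: Negishi coupling of the α-iodoenone should install the C10 methyl group without conjugate addition; no stereocentre is formed.

**Step 3**
Reactants: 3 7-methyl-1,4-dioxaspiro[4.5]dec-6-en-8-one; 4 (1,3-dioxolan-2-ylmethyl)magnesium bromide
Product: 6 (6R,7R)-7-allyl-6-(1,3-dioxolan-2-ylmethyl)-7-methyl-1,4-dioxaspiro[4.5]decan-8-one, via magnesium enolate 5 (not isolated)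
Conditions: 4 (1.5 equiv), Cu(OTf)2 (3 mol %), chiral hydroxyalkyl-imidazolinium NHC precursor (4 mol %), Et2O, −30 °C; then allyl iodide, DMPU, −30 → 0 °C
Reagents that add atoms: allyl iodide, C=CCI
Why: Copper–NHC-catalysed asymmetric conjugate addition of a Grignard reagent to an α-substituted cyclic enone should set C9 under ligand control (ligand enantiomer chosen for the configuration shown), and the magnesium enolate is then allylated anti to the new C9 substituent, creating quaternary C10 with the allyl group trans to the side-chain stub.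

**Step 4**
Reactants: 6 (6R,7R)-7-allyl-6-(1,3-dioxolan-2-ylmethyl)-7-methyl-1,4-dioxaspiro[4.5]decan-8-one
Product: 7 (6R,7R)-6-(1,3-dioxolan-2-ylmethyl)-7-methyl-7-[(E)-prop-1-enyl]-1,4-dioxaspiro[4.5]decan-8-one
Conditions: RuHCl(CO)(PPh3)3 (2 mol %), toluene, 80 °C
Reagents that add atoms: none
Why: Ruthenium hydride-catalysed olefin isomerisation (hydrometalation/β-hydride elimination) should move the terminal double bond one position to the (E)-propenyl group and must stop there because C10 is quaternary; no stereocentre is touched.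

**Step 5**
Reactants: 7 (6R,7R)-6-(1,3-dioxolan-2-ylmethyl)-7-methyl-7-[(E)-prop-1-enyl]-1,4-dioxaspiro[4.5]decan-8-one; 8 methyl pent-4-enoate
Product: 10 methyl 2-[8-hydroxy-6-(1,3-dioxolan-2-ylmethyl)-7-methyl-7-((E)-prop-1-enyl)-1,4-dioxaspiro[4.5]dec-8-yl]pent-4-enoate (C4/C5 diastereomers), via lithium ester enolate 9 (not isolated)
Conditions: LDA, 8, THF, −78 °C; then 7, −78 °C; AcOH quench at −78 °C
Reagents that add atoms: none
Why: Aldol addition of the lithium ester enolate to the ketone (enolisable only at C6) forms the C4–C5 bond; the configurations at C4 and C5 do not matter because C5 becomes trigonal in step 6 and C4 is re-set in step 8.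

**Step 6**
Reactants: 10 aldol adduct (tertiary C5 alcohol)
Product: 11 methyl 2-[6-(1,3-dioxolan-2-ylmethyl)-7-methyl-7-((E)-prop-1-enyl)-1,4-dioxaspiro[4.5]dec-8-en-8-yl]pent-4-enoate (C4 epimers)
Conditions: SOCl2, pyridine, CH2Cl2, −10 → 0 °C
Reagents that add atoms: none
Why: Dehydration through the chlorosulfite (anti elimination) should give mainly the endocyclic C5=C6 olefin because the tetrasubstituted exocyclic enoate is strained against quaternary C10, and any conjugated isomer can be returned to 11 by deconjugative protonation of its dienolate.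

**Step 7**
Reactants: 11 ring B triene ester (C10 propenyl arm, C4 allyl arm, C5=C6)
Product: 13 methyl 8,8:12,12-bis(ethylenedioxy)-13,14,15,16,17,18-hexanorlabd-5-en-19-oate (C4 epimers), via diene 12 (not isolated)
Conditions: second-generation Grubbs catalyst (5 mol %), CH2Cl2 (5 mM), 40 °C; then H2 (5 atm), 40 °C
Reagents that add atoms: none
Why: The Ru alkylidene initiates at the unhindered allyl terminus of the C4 arm and closes onto the C10 propenyl group through a metallacyclobutane that extrudes propene, so the C1=C2 bond is formed and ring A is closed; admission of H2 then converts the spent carbene into a Ru hydride that saturates this bond in the same flask. The closest known reaction type is ring-closing olefin metathesis of a 1,7-diene run as a tandem metathesis–hydrogenation. Ring A closes as a six-membered cyclohexene between two arms on the adjacent ring B carbons C5 and C10, a closure helped by the quaternary C10 and the branched C4. No stereocentre is created: C10 is already fixed, both C4 epimers cyclise and are converged in step 8, and the cis ring olefin disappears on hydrogenation. The step needs ring closure over cross-metathesis, which high dilution and the fixed 1,2-disposition of the arms on the C5=C6 olefin should secure, and saturation of C1=C2 only, which the trisubstituted C5=C6 bond between C4 and quaternary C10 should secure by being inert to the Ru carbene and to the mild Ru hydride.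

**Step 8**
Reactants: 13 Δ5-octalin ester (C4 epimers)
Product: 15 methyl 8,8:12,12-bis(ethylenedioxy)-13,14,15,16,17-pentanorlabd-5-en-19-oate (4α-methyl; 4β-ester), via lithium dienolate 14 (not isolated)
Conditions: LDA, THF, DMPU, −78 °C; MeI, −78 → −20 °C
Reagents that add atoms: iodomethane, CI
Why: Deconjugative α-alkylation of the extended ester dienolate should occur at C4 from the α-face, anti to the axial C10 methyl group, so that the new methyl is α (equatorial) and the ester β (axial) from either C4 epimer.

**Step 9**
Reactants: 15 Δ5-octalin with quaternary C4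
Product: 17 methyl 6α-hydroxy-8,8:12,12-bis(ethylenedioxy)-13,14,15,16,17-pentanorlabdan-19-oate, via alkylborane 16 (not isolated)
Conditions: BH3·THF, THF, 0 °C → rt; then NaOH, H2O2, 0 °C
Reagents that add atoms: borane–tetrahydrofuran complex, B.C1CCOC1 (boron is carried only by 16); hydrogen peroxide, OO
Why: Hydroboration–oxidation puts boron on the less substituted C6 and hydrogen on C5 in a syn addition from the α-face, the face free of the axial C10 methyl and C4 ester groups, so 5α-H (trans ring fusion) and 6α-OH should arise together, the oxidation going with retention.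

**Step 10**
Reactants: 17 6α-alcohol
Product: 18 methyl 6α-acetoxy-8,8:12,12-bis(ethylenedioxy)-13,14,15,16,17-pentanorlabdan-19-oate
Conditions: Ac2O, DMAP (cat.), pyridine, rt
Reagents that add atoms: acetic anhydride, CC(=O)OC(C)=O
Why: DMAP-catalysed acylation of the equatorial secondary alcohol; no stereocentre is affected.

**Step 11**
Reactants: 18 bis-dioxolane acetate
Product: 19 methyl 6α-acetoxy-8,12-dioxo-13,14,15,16,17-pentanorlabdan-19-oate
Conditions: 1 M HCl, THF, rt; crude product used at once
Reagents that add atoms: water, O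
Why: Acid-catalysed hydrolysis of both dioxolanes unmasks the C8 ketone and the C12 aldehyde, and C9, now α to the ketone, keeps its more stable equatorial (β) configuration.

**Step 12**
Reactants: 19 keto aldehyde
Product: 20 methyl (12Z)-6α-acetoxy-13-iodo-8-oxo-14,15,17-trinorlabd-12-en-19-oate
Conditions: EtPPh3I, n-BuLi, THF, 0 °C; I2, −78 °C; NaHMDS, −20 °C; then 19, −78 °C
Reagents that add atoms: ethyltriphenylphosphonium iodide, CC[P+](c1ccccc1)(c1ccccc1)c1ccccc1.[I-]; iodine, II
Why: Stork–Zhao-type Wittig olefination with the α-iodo ylide should react with the aldehyde in preference to the hindered ketone and give the (Z)-iodoalkene (iodine cis to C11) through the kinetically favoured cis-oxaphosphetane.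

**Step 13**
Reactants: 20 keto vinyl iodide
Product: 21 methyl (12Z)-6α-acetoxy-13-iodo-14,15-dinorlabda-8(17),12-dien-19-oate
Conditions: Zn, CH2Br2, TiCl4, THF, CH2Cl2, 0 °C → rt
Reagents that add atoms: dibromomethane, BrCBr
Why: Takai–Lombardo methylenation is non-basic, so the β-acetoxy ketone should give the exocyclic methylene without loss of acetate or epimerisation at C9, and the esters are not attacked.

**Step 14**
Reactants: 21 methylene vinyl iodide
Product: 22 methyl (12Z)-6α-acetoxylabda-8(17),12,14-trien-19-oate (CNP0212193.2)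
Conditions: tributyl(vinyl)stannane, Pd(PPh3)4 (5 mol %), CuI (10 mol %), DMF, rt
Reagents that add atoms: tributyl(vinyl)stannane, C=C[Sn](CCCC)(CCCC)CCCC
Why: Stille coupling proceeds with retention of olefin geometry, so the vinyl group replaces iodine cis to C11 and completes the (12Z)-diene.

**Compound list**
1 | 1,4-dioxaspiro[4.5]dec-6-en-8-one | O=C1C=CC2(CC1)OCCO2 | starting material
2 | 7-iodo-1,4-dioxaspiro[4.5]dec-6-en-8-one | O=C1C(I)=CC2(CC1)OCCO2 | intermediate
3 | 7-methyl-1,4-dioxaspiro[4.5]dec-6-en-8-one | O=C1C(C)=CC2(CC1)OCCO2 | intermediate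
4 | (1,3-dioxolan-2-ylmethyl)magnesium bromide | Br[Mg]CC1OCCO1 | starting material
5 | bromomagnesium enolate of the C9 conjugate adduct | O1CCOC1C[C@H]1C2(OCCO2)CCC(O[Mg]Br)=C1C | intermediate
6 | (6R,7R)-7-allyl-6-(1,3-dioxolan-2-ylmethyl)-7-methyl-1,4-dioxaspiro[4.5]decan-8-one (allyl trans to the C9 stub) | O1CCOC1C[C@H]1C2(OCCO2)CCC(=O)[C@]1(C)CC=C | intermediate
7 | (6R,7R)-6-(1,3-dioxolan-2-ylmethyl)-7-methyl-7-[(E)-prop-1-enyl]-1,4-dioxaspiro[4.5]decan-8-one | O1CCOC1C[C@H]1C2(OCCO2)CCC(=O)[C@]1(C)/C=C/C | intermediate
8 | methyl pent-4-enoate | C=CCCC(=O)OC | starting material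
9 | lithium enolate of methyl pent-4-enoate | C=CCC=C(O[Li])OC | intermediate
10 | aldol adduct, tertiary C5 alcohol (C9, C10 as in 7; mixture at C4 and C5) | O1CCOC1C[C@H]1C2(OCCO2)CCC(O)(C(CC=C)C(=O)OC)[C@]1(C)/C=C/C | intermediate
11 | ring B triene ester with C5=C6 (C4 epimers) | O1CCOC1C[C@H]1C2(OCCO2)CC=C(C(CC=C)C(=O)OC)[C@]1(C)/C=C/C | intermediate
12 | methyl 8,8:12,12-bis(ethylenedioxy)-13,14,15,16,17,18-hexanorlabda-1,5-dien-19-oate (C4 epimers) | O1CCOC1C[C@H]1C2(OCCO2)CC=C3[C@]1(C)C=CCC3C(=O)OC | intermediate
13 | methyl 8,8:12,12-bis(ethylenedioxy)-13,14,15,16,17,18-hexanorlabd-5-en-19-oate (C4 epimers) | O1CCOC1C[C@H]1C2(OCCO2)CC=C3[C@]1(C)CCCC3C(=O)OC | intermediate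
14 | lithium dienolate of 13 | O1CCOC1C[C@H]1C2(OCCO2)CC=C3[C@]1(C)CCCC3=C(O[Li])OC | intermediate
15 | methyl 8,8:12,12-bis(ethylenedioxy)-13,14,15,16,17-pentanorlabd-5-en-19-oate (4α-methyl, 4β-ester) | O1CCOC1C[C@H]1C2(OCCO2)CC=C3[C@]1(C)CCC[C@]3(C)C(=O)OC | intermediate
16 | 6α-boryl-5α-H alkylborane from 15 | O1CCOC1C[C@H]1C2(OCCO2)C[C@H](B)[C@@H]3[C@]1(C)CCC[C@]3(C)C(=O)OC | intermediate
17 | methyl 6α-hydroxy-8,8:12,12-bis(ethylenedioxy)-13,14,15,16,17-pentanorlabdan-19-oate | O1CCOC1C[C@H]1C2(OCCO2)C[C@H](O)[C@@H]3[C@]1(C)CCC[C@]3(C)C(=O)OC | intermediate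
18 | methyl 6α-acetoxy-8,8:12,12-bis(ethylenedioxy)-13,14,15,16,17-pentanorlabdan-19-oate | O1CCOC1C[C@H]1C2(OCCO2)C[C@H](OC(C)=O)[C@@H]3[C@]1(C)CCC[C@]3(C)C(=O)OC | intermediate
19 | methyl 6α-acetoxy-8,12-dioxo-13,14,15,16,17-pentanorlabdan-19-oate | O=CC[C@H]1C(=O)C[C@H](OC(C)=O)[C@@H]2[C@]1(C)CCC[C@]2(C)C(=O)OC | intermediate
20 | methyl (12Z)-6α-acetoxy-13-iodo-8-oxo-14,15,17-trinorlabd-12-en-19-oate | I/C(C)=C\C[C@H]1C(=O)C[C@H](OC(C)=O)[C@@H]2[C@]1(C)CCC[C@]2(C)C(=O)OC | intermediate
21 | methyl (12Z)-6α-acetoxy-13-iodo-14,15-dinorlabda-8(17),12-dien-19-oate | I/C(C)=C\C[C@H]1C(=C)C[C@H](OC(C)=O)[C@@H]2[C@]1(C)CCC[C@]2(C)C(=O)OC | intermediate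
22 | methyl (12Z)-6α-acetoxylabda-8(17),12,14-trien-19-oate | C=C/C(C)=C\C[C@H]1C(=C)C[C@H](OC(C)=O)[C@@H]2[C@]1(C)CCC[C@]2(C)C(=O)OC | target

**Totals.** Total step count: 14. Longest linear sequence: 14 steps (1 → 22).

**Steps most likely to fail**

Step 3. The conjugate addition may stall or lose enantiofacial control, because the enone is both α-substituted and flanked by the ketal carbon. Fallback, setting out from 3: a ligand-free, silyl-accelerated copper-catalysed addition of 4 (CuBr·SMe2, TMSCl, THF, −78 °C) would give the racemic trimethylsilyl enol ether F1. Regeneration of the lithium enolate with MeLi and allylation with allyl iodide would give racemic 6. The wanted enantiomer would be separated from its mirror image, ent-ketone F2, by preparative chromatography on a chiral stationary phase. The route is rejoined at 6.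

Step 5. The ester enolate may enolise the hindered ketone instead of adding, and the congested adduct may undergo retro-aldol cleavage. Fallback, setting out from 7: enolisation towards C6 and triflation (KHMDS, PhNTf2, THF, −78 °C) would give the enol triflate F3. Negishi-type coupling of F3 with the Reformatsky reagent from methyl 2-bromopent-4-enoate and zinc (Pd(dba)2, P(t-Bu)3, THF) would form the C4–C5 bond with the C5=C6 olefin already in place. The route is rejoined at 11.

Step 9. Hydroboration of the trisubstituted olefin between two quaternary carbons may be slow or poorly face-selective, and borane may begin to reduce the ester. Fallback, setting out from 15: epoxidation from the α-face (mCPBA, NaHCO3, CH2Cl2) would give the 5α,6α-epoxide F4. Reductive opening with Cp2TiCl (from Cp2TiCl2 and Mn dust, with collidinium chloride and 1,4-cyclohexadiene in THF) would break the C5–O bond to the tertiary C5 radical. Hydrogen atom transfer to this radical from the open α-face would give the 6α-alcohol with 5α-H. The route is rejoined at 17.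

**Further compounds**
F1 | step 3 | racemic trimethylsilyl enol ether of the conjugate adduct | C[Si](C)(C)OC1=C(C)C(CC2OCCO2)C2(CC1)OCCO2
F2 | step 3 | ent-ketone, (6S,7S)-enantiomer of 6 | O1CCOC1C[C@@H]1C2(OCCO2)CCC(=O)[C@@]1(C)CC=C
F3 | step 5 | enol triflate of 7 (C5=C6) | O1CCOC1C[C@H]1C2(OCCO2)CC=C(OS(=O)(=O)C(F)(F)F)[C@]1(C)/C=C/C
F4 | step 9 | 5α,6α-epoxide of 15 | O1CCOC1C[C@H]1C2(OCCO2)C[C@@H]3O[C@]34[C@]1(C)CCC[C@]4(C)C(=O)OC
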